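The cyclohexanone ring (C1 carbinol carbon, C4 ketone carbon) is cut along its mirror plane into two three-carbon units: the acetone unit C3–C4(=O)–C5 and the unit C2–C1–C6. A palladium-catalysed [3+3] α,α′-annulation of dimethyl 3-oxopentanedioate (1,3-bis-nucleophile) with 2-methylidenepropane-1,3-diyl diacetate (1,3-bis-electrophile), both acyclic and commercial, forms both Cα–Cβ bonds, C2–C3 and C5–C6, in one operation. It exploits the Cs symmetry of the ring, in which C4 and C1 face each other across two identical CH2–CH2 edges. The activating esters are then removed; the methylidene group left at C1 is homologated by a formaldehyde ene reaction, and acylation and Markovnikov hydration at C1 finish the target.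

Key step: step 1

Remark on the chemistry: the target has no stereocentre, because C1 lies on the mirror plane of the ring; the two stereocentres of compound 4 are transient and are removed in step 2.

Step 1
Reactants: 1 dimethyl 3-oxopentanedioate; 2 2-methylidenepropane-1,3-diyl diacetate
Product: 4 dimethyl 5-methylidene-2-oxocyclohexane-1,3-dicarboxylate, via mono-allylated keto diester 3 (not isolated)
Conditions: Pd(PPh3)4 (5 mol %), 1,1,3,3-tetramethylguanidine (2.2 equiv), 1,4-dioxane, 25 to 70 °C, slow addition of 2 to 1 (1.3 equiv)
Reagents that add atoms: none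
Why: Zerovalent palladium ionises one allylic acetate of 2 to a 2-(acetoxymethyl)allyl palladium cation, which the guanidine-generated enolate of 1 attacks at carbon to give 3; ionisation of the second acetate then places a π-allyl unit on the tether, and the remaining doubly activated α′-carbon closes the ring. The closest known reaction type is the double Tsuji–Trost alkylation used for α,α′-annulation of β-keto esters with this same diacetate. The six-membered ring closes by a 6-exo attack of the enolate carbon on a CH2 terminus of the π-allyl unit, whose other terminus is left as the exocyclic methylidene; both termini are equivalent, so no regiochemical question arises. The two new stereocentres (the ester-bearing carbons) are epimerisable, should form as a mixture together with the enol tautomer, and are erased in step 2, so no control is needed. The step needs C- over O-allylation, six- over four-membered ring closure and single over double annulation: the first is secured by the soft π-allyl electrophile and the reversibility of O-allylation under palladium catalysis, the second by ring strain and the higher acidity of the unsubstituted α′-CH2, the third by slow addition of 2 to an excess of 1.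

Step 2
Reactants: 4 dimethyl 5-methylidene-2-oxocyclohexane-1,3-dicarboxylate
Product: 6 4-methylidenecyclohexan-1-one, via mono-ester 5 (not isolated)
Conditions: LiCl (3 equiv), H2O (4 equiv), DMSO, 150 °C
Reagents that add atoms: none
Why: Krapcho dealkoxycarbonylation: chloride demethylates each β-keto ester and the β-keto carboxylates lose CO2 under neutral conditions, which should leave the exocyclic alkene in place.

Step 3
Reactants: 6 4-methylidenecyclohexan-1-one; 7 formaldehyde (used as paraformaldehyde)
Product: 8 4-(2-hydroxyethyl)cyclohex-3-en-1-one
Conditions: Me2AlCl (2.5 equiv), (CH2O)n, CH2Cl2, −20 to 0 °C; aqueous sodium potassium tartrate work-up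
Reagents that add atoms: none
Why: Me2AlCl-promoted carbonyl-ene reaction: the alkene CH2 attacks the complexed formaldehyde and a ring allylic hydrogen is transferred, which moves the double bond into the ring; the excess reagent allows for complexation of the ketone, and the two allylic ring CH2 groups are equivalent, so a single product is expected.

Step 4
Reactants: 8 4-(2-hydroxyethyl)cyclohex-3-en-1-one; 9 hexadecanoyl chloride
Product: 10 2-(4-oxocyclohex-1-en-1-yl)ethyl hexadecanoate
Conditions: pyridine (2 equiv), CH2Cl2, 0 °C
Reagents that add atoms: none
Why: Acylation of a primary alcohol by an acid chloride under weakly basic conditions, mild enough that the β,γ-unsaturated ketone should not move into conjugation.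

Step 5
Reactants: 10 2-(4-oxocyclohex-1-en-1-yl)ethyl hexadecanoate
Product: 12 2-(1-hydroxy-4-oxocyclohexyl)ethyl hexadecanoate, via tertiary hydroperoxide 11 (not isolated)
Conditions: Co(acac)2 (20 mol %), PhSiH3 (2 equiv), O2 (1 atm), iPrOH/THF, 25 °C; then PPh3
Reagents that add atoms: dioxygen, O=O
Why: Mukaiyama hydration: hydrogen-atom transfer from a cobalt hydride to the less substituted alkene carbon gives the tertiary radical at C1, which captures O2, and the peroxide is reduced to the tertiary alcohol; Markovnikov selectivity follows from radical stability, any radical-mediated alkene migration leads back to the same tertiary radical, and no stereocentre arises.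

Compound list
1 | dimethyl 3-oxopentanedioate | COC(=O)CC(=O)CC(=O)OC | starting material
2 | 2-methylidenepropane-1,3-diyl diacetate | CC(=O)OCC(=C)COC(C)=O | starting material
3 | dimethyl 2-[2-(acetoxymethyl)prop-2-en-1-yl]-3-oxopentanedioate | COC(=O)CC(=O)C(CC(=C)COC(C)=O)C(=O)OC | intermediate (not isolated)
4 | dimethyl 5-methylidene-2-oxocyclohexane-1,3-dicarboxylate (mixture of cis and trans isomers and enol form) | COC(=O)C1CC(=C)CC(C(=O)OC)C1=O | intermediate
5 | methyl 5-methylidene-2-oxocyclohexane-1-carboxylate | COC(=O)C1CC(=C)CCC1=O | intermediate (not isolated)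
6 | 4-methylidenecyclohexan-1-one | C=C1CCC(=O)CC1 | intermediate
7 | formaldehyde (used as paraformaldehyde) | C=O | starting material
8 | 4-(2-hydroxyethyl)cyclohex-3-en-1-one | OCCC1=CCC(=O)CC1 | intermediate
9 | hexadecanoyl chloride | CCCCCCCCCCCCCCCC(=O)Cl | starting material
10 | 2-(4-oxocyclohex-1-en-1-yl)ethyl hexadecanoate | CCCCCCCCCCCCCCCC(=O)OCCC1=CCC(=O)CC1 | intermediate
11 | 2-(1-hydroperoxy-4-oxocyclohexyl)ethyl hexadecanoate | CCCCCCCCCCCCCCCC(=O)OCCC1(OO)CCC(=O)CC1 | intermediate (not isolated)
12 | 2-(1-hydroxy-4-oxocyclohexyl)ethyl hexadecanoate | CCCCCCCCCCCCCCCC(=O)OCCC1(O)CCC(=O)CC1 | target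

Total step count: 5. Longest linear sequence: 5 steps (1 → 4 → 6 → 8 → 10 → 12).

Steps most likely to fail

Step 3. The Lewis acid may be sequestered by the ketone, the ketone may be hydroxymethylated at its α-carbon, or the new β,γ-double bond may migrate into conjugation. The fallback sets out from 6 and comes back at 12; it exchanges the roles of the two functionalised ring carbons, which the symmetry of the ring allows, so that the ketone carbon of 6 becomes the carbinol carbon and the methylidene carbon becomes the ketone. Addition of the lithium enolate of ethyl acetate (LiN(iPr)2, EtOAc, THF, −78 °C) to 6 should give ethyl 2-(1-hydroxy-4-methylidenecyclohexyl)acetate F1. Reduction with LiAlH4 (THF, 0 °C) should give 1-(2-hydroxyethyl)-4-methylidenecyclohexan-1-ol F2. Selective acylation of the primary hydroxyl with 9 (pyridine, CH2Cl2, 0 °C) should give 2-(1-hydroxy-4-methylidenecyclohexyl)ethyl hexadecanoate F3. Ozonolysis (O3, CH2Cl2, −78 °C), by way of the ozonide 2-(8-hydroxy-1,2,4-trioxaspiro[4.5]decan-8-yl)ethyl hexadecanoate F4, followed by PPh3, should deliver 12.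

Step 1. A second annulation across the remaining acidic methines (giving a bicyclo[3.3.1]nonanone), intermolecular oligomerisation of 3 before ring closure, or O-allylation may compete. The fallback sets out from 1 and comes back at 4; it replaces π-allyl catalysis by an enamine α,α′-annulation that still forms both bonds in one operation. Condensation of 1 with pyrrolidine (toluene, azeotropic removal of water) should give the β-enamino ester dimethyl 3-(pyrrolidin-1-yl)pent-2-enedioate F5. Heating F5 with commercial 3-chloro-2-(chloromethyl)prop-1-ene (ClCC(=C)CCl), NaI and iPr2NEt in MeCN should effect C-alkylation, transposition of the enamine to the other α-carbon and ring-closing C-alkylation, to give dimethyl 5-methylidene-2-(pyrrolidin-1-yl)cyclohex-1-ene-1,3-dicarboxylate F6. Dilute aqueous AcOH should hydrolyse F6 to 4.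

Step 5. The tertiary radical may be reduced to the C–H compound instead of being oxygenated, or the silane may reduce the ketone. The fallback sets out from 10 and comes back at 12; it installs the tertiary hydroxyl by an ionic sequence. Epoxidation (mCPBA, NaHCO3, CH2Cl2, 0 °C) should give 2-(4-oxo-7-oxabicyclo[4.1.0]heptan-1-yl)ethyl hexadecanoate F7. Base-induced β-elimination of the β,γ-epoxy ketone (Et3N, CH2Cl2, 25 °C) should give 2-(1-hydroxy-4-oxocyclohex-2-en-1-yl)ethyl hexadecanoate F8. Hydrogenation of the enone double bond (H2, palladium on carbon, EtOAc) should give 12.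

Further compounds
F1 | step 3 | ethyl 2-(1-hydroxy-4-methylidenecyclohexyl)acetate | CCOC(=O)CC1(O)CCC(=C)CC1
F2 | step 3 | 1-(2-hydroxyethyl)-4-methylidenecyclohexan-1-ol | OCCC1(O)CCC(=C)CC1
F3 | step 3 | 2-(1-hydroxy-4-methylidenecyclohexyl)ethyl hexadecanoate | CCCCCCCCCCCCCCCC(=O)OCCC1(O)CCC(=C)CC1
F4 | step 3 | 2-(8-hydroxy-1,2,4-trioxaspiro[4.5]decan-8-yl)ethyl hexadecanoate | CCCCCCCCCCCCCCCC(=O)OCCC1(O)CCC2(CC1)OCOO2
F5 | step 1 | dimethyl 3-(pyrrolidin-1-yl)pent-2-enedioate | COC(=O)C=C(CC(=O)OC)N1CCCC1
F6 | step 1 | dimethyl 5-methylidene-2-(pyrrolidin-1-yl)cyclohex-1-ene-1,3-dicarboxylate | COC(=O)C1=C(N2CCCC2)C(C(=O)OC)CC(=C)C1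
F7 | step 5 | 2-(4-oxo-7-oxabicyclo[4.1.0]heptan-1-yl)ethyl hexadecanoate | CCCCCCCCCCCCCCCC(=O)OCCC12CCC(=O)CC1O2
F8 | step 5 | 2-(1-hydroxy-4-oxocyclohex-2-en-1-yl)ethyl hexadecanoate | CCCCCCCCCCCCCCCC(=O)OCCC1(O)C=CC(=O)CC1
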